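**Retrosynthetic overview**
1. Target 40 ← acetylation and deprotection ← ring-closing metathesis at C5=C6 of a seco-diene that already carries ring A and the γ-lactone.
2. γ-Lactone (C7, C8, C17) ← phenylselenolactonisation of a γ,δ-unsaturated acid; C8 carbinol ← chelation-controlled Reformatsky addition to an α-alkoxy propenyl ketone.
3. C9/C10 ← Eschenmoser–Claisen rearrangement plus enolate hydroxylation on a C12 allylic alcohol, itself from epoxidation/Wharton transposition of the carvone enone.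
4. Key C1–C2 bond ← intermolecular aldol of the (S)-carvone lithium enolate with 5-silyloxypentanal, then oxidation, C-methylation (quaternary C1) and CBS reduction.
5. Ring order: ring A (from carvone) → γ-lactone → ten-membered ring.

Assumption: briarane numbering (C1–C20) is used for locants; TBDPS = tert-butyldiphenylsilyl, PMB = 4-methoxybenzyl; target = (1S,2R,5E,7S,8R,9R,10S,14S,17R). The route is a design, not an executed synthesis.

**Step 1**
Reactants: 1 pentane-1,5-diol
Product: 2 5-(TBDPS-oxy)pentan-1-ol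
Conditions: NaH (1.0 equiv), THF, 0 °C; TBDPSCl (1.0 equiv), rt
Reagents that add atoms: tert-butyldiphenylsilyl chloride, CC(C)(C)[Si](Cl)(c1ccccc1)c1ccccc1
Why: Monosilylation of the sparingly soluble mono-alkoxide of a symmetrical diol (silyl ether formation) gives the mono-ether selectively; no stereocentre.

**Step 2**
Reactants: 2 5-(TBDPS-oxy)pentan-1-ol
Product: 3 5-(TBDPS-oxy)pentanal
Conditions: Dess–Martin periodinane, pyridine, CH2Cl2, 0 °C to rt
Reagents that add atoms: none
Why: Dess–Martin oxidation stops cleanly at the aldehyde and tolerates the silyl ether.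

**Step 3**
Reactants: 4 (S)-(+)-carvone; 3 5-(TBDPS-oxy)pentanal
Product: 6 C1–C2 aldol adduct, via carvone lithium enolate 5 (not isolated)
Conditions: LiN(iPr)2, THF, −78 °C; then 3, −78 °C; aq NH4Cl
Reagents that add atoms: none
Why: Kinetic α′-deprotonation of carvone and intermolecular aldol addition join ring A to the C2–C5/C16 chain, the aldehyde adding anti to the isopropenyl group; the carbinol configuration is irrelevant because it is oxidised next.

**Step 4**
Reactants: 6 aldol adduct
Product: 7 C2,C10 β-diketone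
Conditions: Dess–Martin periodinane, CH2Cl2, rt
Reagents that add atoms: none
Why: Dess–Martin oxidation of the β-hydroxy ketone gives the 1,3-diketone, which activates C1 for clean C-alkylation.

**Step 5**
Reactants: 7 β-diketone
Product: 8 C1-methylated diketone
Conditions: K2CO3, MeI, acetone, rt
Reagents that add atoms: iodomethane, CI
Why: C-alkylation of the soft β-diketone enolate with MeI occurs anti to the neighbouring C14 isopropenyl group, setting quaternary C1 with C15 trans to the C14 substituent.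

**Step 6**
Reactants: 8 C1-methylated diketone
Product: 9 (2R)-hydroxy enone
Conditions: (S)-2-methyl-CBS-oxazaborolidine (20 mol %), catecholborane, toluene, −78 °C; MeOH, pH 7 buffer
Reagents that add atoms: none
Why: Corey–Bakshi–Shibata reduction attacks the saturated C2 ketone in preference to the hindered conjugated C10 ketone, and the (S)-catalyst (large group = quaternary C1, small group = CH2) delivers the 2R alcohol; catecholborane does not hydroborate the isopropenyl group.

**Step 7**
Reactants: 9 (2R)-hydroxy enone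
Product: 11 enone 2,14-diacetate, via methoxy hydroperoxide 10 (not isolated)
Conditions: O3, CH2Cl2/MeOH, −78 °C; then Ac2O, Et3N, DMAP, CH2Cl2, 0 to 40 °C
Reagents that add atoms: ozone, [O-][O+]=O; acetic anhydride, CC(=O)OC(C)=O
Why: Selective ozonolysis of the electron-rich isopropenyl group followed by Criegee rearrangement of the peracetate moves C14 from carbon to oxygen with retention (14S acetate); the C2 hydroxyl is acetylated at the same time so that no β-hydroxy ketone meets base later.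

**Step 8**
Reactants: 11 enone 2,14-diacetate
Product: 12 11,12-epoxy ketone
Conditions: t-BuOOH, DBU, CH2Cl2, 0 °C to rt
Reagents that add atoms: tert-butyl hydroperoxide, CC(C)(C)OO
Why: Weitz–Scheffer nucleophilic epoxidation adds the peroxide axially at C12 anti to the C14 acetoxy group (as in carvone), placing the epoxide on the face of the C15 methyl; anhydrous conditions spare the acetates.

**Step 9**
Reactants: 12 11,12-epoxy ketone
Product: 14 C12 allylic alcohol diacetate, via epoxy hydrazone 13 (not isolated)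
Conditions: N2H4·H2O, AcOH (cat.), MeOH, 0 °C to rt
Reagents that add atoms: none
Why: Wharton transposition (hydrazone formation, epoxide opening, loss of N2) gives the C10=C11 alkene and keeps the C12–O bond, so the C12 hydroxyl is cis to C15; any acetate lost here is removed anyway in step 10.

**Step 10**
Reactants: 14 C12 allylic alcohol diacetate
Product: 15 2,12,14-triol
Conditions: K2CO3 (cat.), MeOH, rt
Reagents that add atoms: none
Why: Base-catalysed transesterification removes both acetates; it is safe here because the C10 ketone (retro-aldol risk) is gone.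

**Step 11**
Reactants: 15 2,12,14-triol
Product: 16 2,14-acetonide allylic alcohol
Conditions: Me2C(OMe)2, PPTS (cat.), CH2Cl2, rt
Reagents that add atoms: 2,2-dimethoxypropane, COC(C)(C)OC
Why: Acetonide formation is selective for the syn-1,3-diol at C2/C14 (six-membered dioxane); the C12 hydroxyl is trans-disposed to C14–O and stays free.

**Step 12**
Reactants: 16 2,14-acetonide allylic alcohol; 17 N,N-dimethylacetamide dimethyl acetal
Product: 19 C10 dimethylacetamide, via ketene N,O-acetal 18 (not isolated)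
Conditions: xylene, 140 °C, removal of MeOH
Reagents that add atoms: none
Why: Eschenmoser–Claisen rearrangement forms the hindered C9–C10 bond intramolecularly and suprafacially, transferring the C12–O configuration to C10 (C9 cis to C15, 10S) and generating the C11=C12 trisubstituted alkene.

**Step 13**
Reactants: 19 C10 dimethylacetamide
Product: 21 (9R)-α-hydroxy amide, via amide lithium enolate 20 (not isolated)
Conditions: LiN(iPr)2, THF, −78 °C; (camphorsulfonyl)oxaziridine, −78 to −40 °C; aq NH4Cl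
Reagents that add atoms: (camphorsulfonyl)oxaziridine, CC1(C)C2CCC13CS(=O)(=O)N4OC34C2
Why: Davis enolate oxidation; in the A(1,3)-minimised Z-enolate H-10 eclipses the enolate and the oxidant approaches anti to the quaternary C1, which gives 9R.

**Step 14**
Reactants: 21 (9R)-α-hydroxy amide
Product: 22 C9 PMB ether
Conditions: NaH, 4-methoxybenzyl chloride, Bu4NI (cat.), THF/DMF, 0 °C to rt
Reagents that add atoms: 4-methoxybenzyl chloride, COc1ccc(CCl)cc1
Why: Williamson etherification installs a chelating ether that survives to the end and is removable with DDQ after the acetates are in place.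

**Step 15**
Reactants: 22 C9 PMB ether; 23 (E)-1-bromoprop-1-ene
Product: 25 (E)-propenyl ketone, via tetrahedral lithium alkoxide 24 (not isolated)
Conditions: 23, t-BuLi (2 equiv), Et2O, −78 °C; then 22, THF, −78 to −20 °C; cold aq NH4Cl
Reagents that add atoms: none
Why: Lithium–bromine exchange retains the E geometry and the alkenyllithium undergoes acyl substitution on the α-alkoxy amide through a chelated tetrahedral adduct that collapses only on quench, so no over-addition occurs.

**Step 16**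
Reactants: 25 (E)-propenyl ketone; 26 methyl 2-bromopropanoate
Product: 27 (8R)-β-hydroxy ester
Conditions: Zn dust (Me3SiCl-activated), THF, 0 °C to rt; aq NH4Cl
Reagents that add atoms: none
Why: Reformatsky 1,2-addition under Cram-chelate control (zinc bridging the C8 carbonyl and the C9 PMB ether) attacks from the H-9 side, anti to C10, setting 8R; C17 forms as an epimer mixture and is fixed in step 20.

**Step 17**
Reactants: 27 (8R)-β-hydroxy ester
Product: 28 β-hydroxy acid
Conditions: LiOH, THF/MeOH/H2O, rt; then 1 M HCl to pH 4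
Reagents that add atoms: lithium hydroxide, [Li+].[OH-]
Why: Saponification of the methyl ester frees the carboxylate needed as the internal nucleophile; the carboxylate resists retro-aldol cleavage.

**Step 18**
Reactants: 28 β-hydroxy acid
Product: 29 phenylseleno lactone
Conditions: PhSeCl, K2CO3, CH2Cl2, −78 °C
Reagents that add atoms: phenylselenenyl chloride, Cl[Se]c1ccccc1
Why: Phenylselenolactonisation (5-exo, anti addition across the E alkene) closes the γ-lactone with the C6 side chain trans to the bulky C9 substituent on C8 and cis to the C8 hydroxyl, which is the C7 configuration of the target.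

**Step 19**
Reactants: 29 phenylseleno lactone
Product: 31 C7 vinyl lactone, via selenoxide 30 (not isolated)
Conditions: 30 % H2O2, pyridine, THF, 0 °C to rt
Reagents that add atoms: none
Why: Selenoxide syn-elimination proceeds away from the oxygen-bearing C7 and so delivers the terminal vinyl group at C6.

**Step 20**
Reactants: 31 C7 vinyl lactone
Product: 32 (17R)-vinyl lactone
Conditions: DBU (0.2 equiv), toluene, 40 °C
Reagents that add atoms: none
Why: Base-mediated epimerisation α to the lactone carbonyl funnels the mixture to the thermodynamic isomer with C18 anti to the C9 chain on C8 (17R).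

**Step 21**
Reactants: 32 (17R)-vinyl lactone
Product: 33 C16 primary alcohol
Conditions: HF·pyridine, pyridine, THF, 0 °C to rt
Reagents that add atoms: none
Why: Buffered fluoride desilylation removes the TBDPS ether without touching the acetonide, PMB ether or β-hydroxy lactone.

**Step 22**
Reactants: 33 C16 primary alcohol
Product: 34 C16 aldehyde
Conditions: Dess–Martin periodinane, pyridine, CH2Cl2, 0 °C to rt
Reagents that add atoms: none
Why: Dess–Martin oxidation of the only primary alcohol; the tertiary C8 hydroxyl cannot be oxidised.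

**Step 23**
Reactants: 34 C16 aldehyde
Product: 35 C5-methylene aldehyde
Conditions: 37 % aq CH2O, pyrrolidine (10 mol %), propanoic acid (10 mol %), i-PrOH, 45 °C
Reagents that add atoms: formaldehyde, C=O
Why: Organocatalytic Mannich-type α-methylenation (enamine addition to formaldehyde, then elimination) installs the 1,1-disubstituted alkene at C5.

**Step 24**
Reactants: 35 C5-methylene aldehyde
Product: 36 seco-diene allylic alcohol
Conditions: NaBH4, CeCl3·7H2O, MeOH, −40 °C
Reagents that add atoms: none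
Why: Luche 1,2-reduction gives the 2-substituted allylic alcohol (C16–OH) and leaves the lactone intact.

**Step 25**
Reactants: 36 seco-diene allylic alcohol
Product: 37 ten-membered macrocycle
Conditions: second-generation Grubbs catalyst (10 mol %), 1,4-benzoquinone (cat.), toluene (0.5 mM), 90 °C
Reagents that add atoms: none
Why: Ring-closing metathesis between the C7 vinyl group and the C5 methylene closes the ten-membered ring; the ring size and the trans-fused ring A and lactone allow only the ring-cis (5E) trisubstituted alkene.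

**Step 26**
Reactants: 37 ten-membered macrocycle
Product: 38 2,8,14,16-tetraol
Conditions: AcOH/H2O (4:1), 45 °C
Reagents that add atoms: none
Why: Mild acidic acetal hydrolysis removes the acetonide; the PMB ether, lactone and allylic alcohol are stable.

**Step 27**
Reactants: 38 2,8,14,16-tetraol
Product: 39 2,14,16-triacetate C9 PMB ether
Conditions: Ac2O, pyridine, DMAP (cat.), CH2Cl2, 0 °C to rt
Reagents that add atoms: acetic anhydride, CC(=O)OC(C)=O
Why: DMAP-catalysed acetylation esterifies the primary C16 and secondary C2 and C14 hydroxyls; the tertiary C8 hydroxyl is unreactive and C9 is masked.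

**Step 28**
Reactants: 39 2,14,16-triacetate C9 PMB ether
Product: 40 target CNP0322315.2
Conditions: DDQ, CH2Cl2/pH 7 phosphate buffer (10:1), 0 °C
Reagents that add atoms: none
Why: Oxidative PMB ether cleavage with DDQ in wet solvent frees the C9 hydroxyl without affecting acetates, alkenes or the lactone.

**Compound list**
1 | pentane-1,5-diol | OCCCCCO | starting material
2 | 5-(TBDPS-oxy)pentan-1-ol | OCCCCCO[Si](c1ccccc1)(c1ccccc1)C(C)(C)C | intermediate
3 | 5-(TBDPS-oxy)pentanal | O=CCCCCO[Si](c1ccccc1)(c1ccccc1)C(C)(C)C | intermediate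
4 | (S)-(+)-carvone | O=C1C(C)=CC[C@H](C(C)=C)C1 | starting material
5 | carvone lithium enolate (C1=C10 enolate, 14S) | [Li]OC1=C[C@@H](C(C)=C)CC=C1C | intermediate
6 | aldol adduct: carvone bearing a 1-hydroxy-5-(TBDPS-oxy)pentyl chain at C1, trans to the isopropenyl group, C2 carbinol epimers | O=C1C(C)=CC[C@H](C(C)=C)[C@H]1C(O)CCCCO[Si](c3ccccc3)(c3ccccc3)C(C)(C)C | intermediate
7 | C2,C10 β-diketone (C1 enolisable, 14S) | O=C1C(C)=CC[C@H](C(C)=C)C1C(=O)CCCCO[Si](c3ccccc3)(c3ccccc3)C(C)(C)C | intermediate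
8 | C1-methylated diketone, C15 trans to isopropenyl (C1, C14 as in 40) | O=C1C(C)=CC[C@H](C(C)=C)[C@]1(C)C(=O)CCCCO[Si](c3ccccc3)(c3ccccc3)C(C)(C)C | intermediate
9 | (2R)-hydroxy enone (C1, C2, C14 as in 40) | O=C1C(C)=CC[C@H](C(C)=C)[C@]1(C)[C@H](O)CCCCO[Si](c3ccccc3)(c3ccccc3)C(C)(C)C | intermediate
10 | α-methoxy hydroperoxide from ozonolysis of 9 in methanol (peroxy carbon epimers) | O=C1C(C)=CC[C@H](C(C)(OC)OO)[C@]1(C)[C@H](O)CCCCO[Si](c3ccccc3)(c3ccccc3)C(C)(C)C | intermediate
11 | enone 2,14-diacetate (1S,2R,14S) | O=C1C(C)=CC[C@H](OC(C)=O)[C@]1(C)[C@H](OC(C)=O)CCCCO[Si](c3ccccc3)(c3ccccc3)C(C)(C)C | intermediate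
12 | 11,12-epoxy-10-ketone diacetate, epoxide cis to C15 | O=C1[C@@]2(C)O[C@H]2C[C@H](OC(C)=O)[C@]1(C)[C@H](OC(C)=O)CCCCO[Si](c3ccccc3)(c3ccccc3)C(C)(C)C | intermediate
13 | hydrazone of 12 | NN=C1[C@@]2(C)O[C@H]2C[C@H](OC(C)=O)[C@]1(C)[C@H](OC(C)=O)CCCCO[Si](c3ccccc3)(c3ccccc3)C(C)(C)C | intermediate
14 | C12 allylic alcohol 2,14-diacetate (C10=C11; 12-OH cis to C15) | C1=C(C)[C@@H](O)C[C@H](OC(C)=O)[C@]1(C)[C@H](OC(C)=O)CCCCO[Si](c3ccccc3)(c3ccccc3)C(C)(C)C | intermediate
15 | 2,12,14-triol | C1=C(C)[C@@H](O)C[C@H](O)[C@]1(C)[C@H](O)CCCCO[Si](c3ccccc3)(c3ccccc3)C(C)(C)C | intermediate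
16 | 2,14-O-isopropylidene C12 allylic alcohol | C1=C(C)[C@@H](O)C[C@H](O2)[C@]1(C)[C@H](OC2(C)C)CCCCO[Si](c3ccccc3)(c3ccccc3)C(C)(C)C | intermediate
17 | N,N-dimethylacetamide dimethyl acetal (1,1-dimethoxy-N,N-dimethylethanamine) | CC(OC)(OC)N(C)C | starting material
18 | C12 O-allyl ketene N,O-acetal | C1=C(C)[C@@H](OC(=C)N(C)C)C[C@H](O2)[C@]1(C)[C@H](OC2(C)C)CCCCO[Si](c3ccccc3)(c3ccccc3)C(C)(C)C | intermediate
19 | C10 N,N-dimethylacetamide (10S; C11=C12; C9 cis to C15) | CN(C)C(=O)C[C@H]1C(C)=CC[C@H](O2)[C@]1(C)[C@H](OC2(C)C)CCCCO[Si](c3ccccc3)(c3ccccc3)C(C)(C)C | intermediate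
20 | lithium Z-enolate of amide 19 | CN(C)/C(O[Li])=C/[C@H]1C(C)=CC[C@H](O2)[C@]1(C)[C@H](OC2(C)C)CCCCO[Si](c3ccccc3)(c3ccccc3)C(C)(C)C | intermediate
21 | (9R)-α-hydroxy amide (C1, C2, C9, C10, C14 as in 40) | CN(C)C(=O)[C@H](O)[C@H]1C(C)=CC[C@H](O2)[C@]1(C)[C@H](OC2(C)C)CCCCO[Si](c3ccccc3)(c3ccccc3)C(C)(C)C | intermediate
22 | C9 PMB ether of 21 | CN(C)C(=O)[C@H](OCc4ccc(OC)cc4)[C@H]1C(C)=CC[C@H](O2)[C@]1(C)[C@H](OC2(C)C)CCCCO[Si](c3ccccc3)(c3ccccc3)C(C)(C)C | intermediate
23 | (E)-1-bromoprop-1-ene | C/C=C/Br | starting material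
24 | tetrahedral lithium alkoxide from propenyllithium and 22 (C8 epimers) | C/C=C/C(O[Li])(N(C)C)[C@H](OCc4ccc(OC)cc4)[C@H]1C(C)=CC[C@H](O2)[C@]1(C)[C@H](OC2(C)C)CCCCO[Si](c3ccccc3)(c3ccccc3)C(C)(C)C | intermediate
25 | (E)-propenyl ketone (C8 ketone, C9 PMB ether) | C/C=C/C(=O)[C@H](OCc4ccc(OC)cc4)[C@H]1C(C)=CC[C@H](O2)[C@]1(C)[C@H](OC2(C)C)CCCCO[Si](c3ccccc3)(c3ccccc3)C(C)(C)C | intermediate
26 | methyl 2-bromopropanoate (racemic) | COC(=O)C(C)Br | starting material
27 | (8R)-β-hydroxy methyl ester, C8 as in 40, C17 epimers | COC(=O)C(C)[C@@](/C=C/C)(O)[C@H](OCc4ccc(OC)cc4)[C@H]1C(C)=CC[C@H](O2)[C@]1(C)[C@H](OC2(C)C)CCCCO[Si](c3ccccc3)(c3ccccc3)C(C)(C)C | intermediate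
28 | (8R)-β-hydroxy acid, C17 epimers | OC(=O)C(C)[C@@](/C=C/C)(O)[C@H](OCc4ccc(OC)cc4)[C@H]1C(C)=CC[C@H](O2)[C@]1(C)[C@H](OC2(C)C)CCCCO[Si](c3ccccc3)(c3ccccc3)C(C)(C)C | intermediate
29 | phenylseleno γ-lactone (C7, C8 as in 40; anti adduct at C6; C17 epimers) | C[C@H]([Se]c7ccccc7)[C@@H]1OC(=O)C(C)[C@@]1(O)[C@H](OCc4ccc(OC)cc4)[C@H]1C(C)=CC[C@H](O2)[C@]1(C)[C@H](OC2(C)C)CCCCO[Si](c3ccccc3)(c3ccccc3)C(C)(C)C | intermediate
30 | selenoxide of 29 | C[C@H]([Se](=O)c7ccccc7)[C@@H]1OC(=O)C(C)[C@@]1(O)[C@H](OCc4ccc(OC)cc4)[C@H]1C(C)=CC[C@H](O2)[C@]1(C)[C@H](OC2(C)C)CCCCO[Si](c3ccccc3)(c3ccccc3)C(C)(C)C | intermediate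
31 | C7 vinyl γ-lactone (7S,8R; C17 epimers) | C=C[C@@H]1OC(=O)C(C)[C@@]1(O)[C@H](OCc4ccc(OC)cc4)[C@H]1C(C)=CC[C@H](O2)[C@]1(C)[C@H](OC2(C)C)CCCCO[Si](c3ccccc3)(c3ccccc3)C(C)(C)C | intermediate
32 | (7S,8R,17R)-vinyl lactone, all stereocentres as in 40 | C=C[C@@H]1OC(=O)[C@H](C)[C@@]1(O)[C@H](OCc4ccc(OC)cc4)[C@H]1C(C)=CC[C@H](O2)[C@]1(C)[C@H](OC2(C)C)CCCCO[Si](c3ccccc3)(c3ccccc3)C(C)(C)C | intermediate
33 | C16 primary alcohol | C=C[C@@H]1OC(=O)[C@H](C)[C@@]1(O)[C@H](OCc4ccc(OC)cc4)[C@H]1C(C)=CC[C@H](O2)[C@]1(C)[C@H](OC2(C)C)CCCCO | intermediate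
34 | C16 aldehyde | C=C[C@@H]1OC(=O)[C@H](C)[C@@]1(O)[C@H](OCc4ccc(OC)cc4)[C@H]1C(C)=CC[C@H](O2)[C@]1(C)[C@H](OC2(C)C)CCCC=O | intermediate
35 | C5-methylene C16 aldehyde | C=C[C@@H]1OC(=O)[C@H](C)[C@@]1(O)[C@H](OCc4ccc(OC)cc4)[C@H]1C(C)=CC[C@H](O2)[C@]1(C)[C@H](OC2(C)C)CCC(=C)C=O | intermediate
36 | seco-diene allylic alcohol (C5 methylene, C16-OH, C7 vinyl) | C=C[C@@H]1OC(=O)[C@H](C)[C@@]1(O)[C@H](OCc4ccc(OC)cc4)[C@H]1C(C)=CC[C@H](O2)[C@]1(C)[C@H](OC2(C)C)CCC(=C)CO | intermediate
37 | ten-membered macrocycle: 2,14-acetonide, C9 PMB ether, C16-OH, 5E | OC/C1=C/[C@@H]2OC(=O)[C@H](C)[C@@]2(O)[C@H](OCc4ccc(OC)cc4)[C@H]2C(C)=CC[C@H](O3)[C@]2(C)[C@H](OC3(C)C)CC1 | intermediate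
38 | 2,8,14,16-tetraol C9 PMB ether | OC/C1=C/[C@@H]2OC(=O)[C@H](C)[C@@]2(O)[C@H](OCc4ccc(OC)cc4)[C@H]2C(C)=CC[C@H](O)[C@]2(C)[C@H](O)CC1 | intermediate
39 | 2,14,16-triacetate C9 PMB ether | CC(=O)OC/C1=C/[C@@H]2OC(=O)[C@H](C)[C@@]2(O)[C@H](OCc4ccc(OC)cc4)[C@H]2C(C)=CC[C@H](OC(C)=O)[C@]2(C)[C@H](OC(C)=O)CC1 | intermediate
40 | CNP0322315.2, (1S,2R,5E,7S,8R,9R,10S,14S,17R)-2,14,16-triacetoxy-8,9-dihydroxybriara-5,11-dien-19,7-olide (8,17-lactone ring) | CC(=O)OC/C1=C/[C@@H]2OC(=O)[C@H](C)[C@@]2(O)[C@H](O)[C@H]2C(C)=CC[C@H](OC(C)=O)[C@]2(C)[C@H](OC(C)=O)CC1 | target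

**Totals and risks**
Total step count: 28. Longest linear sequence: 28 steps (1 → 40; 26 steps counted from carvone 4).

Step 25 (ring-closing metathesis to a ten-membered trisubstituted alkene) is the most likely to fail through oligomerisation or no turnover at the 1,1-disubstituted alkene. The fallback sets out from aldehyde 34. OsO4 (cat.)/NaIO4 with 2,6-lutidine in dioxane/H2O cleaves the monosubstituted vinyl group in preference to the hindered trisubstituted ring A alkene and gives the C6,C16-dialdehyde F1. An intramolecular aldol condensation under high dilution (piperidinium acetate, MeCN, 40 °C), with the unbranched C16 aldehyde as the enamine donor through C5 and the α-oxygenated C6 aldehyde as the acceptor, closes the ring to the macrocyclic (E)-enal F2, whose geometry (CHO trans to C7) is the ring-cis one. NaBH4/CeCl3·7H2O reduction then returns to the route at 37.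

Step 9 (Wharton transposition) may stall because the C10 ketone is flanked by the quaternary C1 and forms a hydrazone slowly. The fallback sets out from epoxy ketone 12. NaBH4/CeCl3·7H2O at −78 °C gives the C10 epoxy alcohol F3 (either epimer serves), and 1,1′-thiocarbonyldiimidazole with DMAP converts it into the O-thiocarbonylimidazolide F4. Bu3SnH/AIBN in toluene at 80 °C generates the C10 radical, which opens the epoxide to the C12 alkoxyl radical and, after hydrogen transfer, gives the same allylic alcohol; the route is rejoined at 14.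

Step 18 (selenolactonisation) may give poor control at C7 or competing addition of PhSeCl to the ring A alkene. The fallback sets out from acid 28. Equilibrating iodolactonisation (I2, MeCN, rt) gives under thermodynamic control the iodo lactone F5 with the C6 side chain trans to the C9 substituent. Displacement with PhSeNa (from PhSeSePh/NaBH4, EtOH) gives the C6-epimeric phenylseleno lactone F6, which on the oxidation of step 19 eliminates to the same vinyl lactone; the route is rejoined at 31.

**Further compounds**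
F1 | step 25 | C6,C16-dialdehyde (vinyl group of 34 cleaved to the C6 aldehyde) | O=C[C@@H]1OC(=O)[C@H](C)[C@@]1(O)[C@H](OCc4ccc(OC)cc4)[C@H]1C(C)=CC[C@H](O2)[C@]1(C)[C@H](OC2(C)C)CCCC=O
F2 | step 25 | macrocyclic (5E)-enal (C16 aldehyde on the ten-membered ring) | O=C/C1=C/[C@@H]2OC(=O)[C@H](C)[C@@]2(O)[C@H](OCc4ccc(OC)cc4)[C@H]2C(C)=CC[C@H](O3)[C@]2(C)[C@H](OC3(C)C)CC1
F3 | step 9 | C10 epoxy alcohol diacetate (C10 epimers) | OC1[C@@]2(C)O[C@H]2C[C@H](OC(C)=O)[C@]1(C)[C@H](OC(C)=O)CCCCO[Si](c3ccccc3)(c3ccccc3)C(C)(C)C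
F4 | step 9 | C10 O-(imidazol-1-ylthiocarbonyl) epoxy alcohol diacetate | S=C(n5ccnc5)OC1[C@@]2(C)O[C@H]2C[C@H](OC(C)=O)[C@]1(C)[C@H](OC(C)=O)CCCCO[Si](c3ccccc3)(c3ccccc3)C(C)(C)C
F5 | step 18 | C6 iodo γ-lactone (C7, C8 as in 40; C17 epimers) | C[C@H](I)[C@@H]1OC(=O)C(C)[C@@]1(O)[C@H](OCc4ccc(OC)cc4)[C@H]1C(C)=CC[C@H](O2)[C@]1(C)[C@H](OC2(C)C)CCCCO[Si](c3ccccc3)(c3ccccc3)C(C)(C)C
F6 | step 18 | C6-epimeric phenylseleno γ-lactone | C[C@@H]([Se]c7ccccc7)[C@@H]1OC(=O)C(C)[C@@]1(O)[C@H](OCc4ccc(OC)cc4)[C@H]1C(C)=CC[C@H](O2)[C@]1(C)[C@H](OC2(C)C)CCCCO[Si](c3ccccc3)(c3ccccc3)C(C)(C)C
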